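**Strategy.** Everything rests on opening both rings of the naphthoquinone to the acyclic chain C8–C8a–C1–C2=C3–C4–C4a–C5. The feature exploited is the 2,8-relationship. The C8 methyl of benzenoid ring B sits peri to the C1 carbonyl of quinone ring A, that carbonyl neighbours the C2 methyl, and hexaprenyl is on C3. In the open chain this pattern is pure connectivity. A rhodium-catalysed [2+2+2] cycloaddition of the diyne with acetylene forms C4a–C8a, C5–C6 and C7–C8 and closes rings A and B in one operation. The precursor is a tetrasubstituted Z-alkene (C2 methyl, C3 hexaprenyl). Its cis arms are silyl-protected propargylic carbinols, propynyl at C1 and ethynyl at C4.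

Key step: step 17

Assumption: the target has no stereocentre. The C1 and C4 carbinol carbons and the sulfonyl-bearing carbon of the C30 sulfone are therefore carried as stereorandom mixtures that are erased later, and only alkene geometry is controlled. (2E,6E)-Farnesyl bromide and ethynylmagnesium bromide solution are taken as commercial.

Step 1
Reactants: 1 (2E,6E)-farnesol
Product: 2 (2E,6E)-farnesyl tert-butyldiphenylsilyl ether
Conditions: TBDPSCl, imidazole, DMF, rt
Reagents that add atoms: tert-butyl(chloro)diphenylsilane CC(C)(C)[Si](Cl)(c1ccccc1)c1ccccc1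
Why: Standard silylation of a primary allylic alcohol gives an ether that survives the oxidation, carbanion and hydride steps ahead and is not ionised by zerovalent palladium.

Step 2
Reactants: 2 (2E,6E)-farnesyl tert-butyldiphenylsilyl ether
Product: 3 (2E,6E,10E)-12-(tert-butyldiphenylsilyloxy)-2,6,10-trimethyldodeca-2,6,10-trien-1-ol
Conditions: SeO2 (0.1 equiv), t-BuOOH, salicylic acid (0.1 equiv), CH2Cl2, 0 °C → rt, stopped at partial conversion, 2 recycled
Reagents that add atoms: tert-butyl hydroperoxide CC(C)(C)OO (oxygen source), relayed by SeO2 O=[Se]=O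
Why: In this catalytic Riley allylic oxidation the ene reaction and [2,3]-sigmatropic shift select the most electron-rich terminal alkene and oxygenate only its E methyl group, which fixes the future 10'E geometry.

Step 3
Reactants: 3 (2E,6E,10E)-12-(tert-butyldiphenylsilyloxy)-2,6,10-trimethyldodeca-2,6,10-trien-1-ol
Product: 4 (2E,6E,10E)-12-bromo-3,7,11-trimethyldodeca-2,6,10-trienyl tert-butyldiphenylsilyl ether
Conditions: CBr4, PPh3, CH2Cl2, 0 °C
Reagents that add atoms: carbon tetrabromide BrC(Br)(Br)Br
Why: The Appel reaction replaces the primary allylic hydroxyl by SN2 under neutral conditions, without allylic transposition or loss of the silyl ether.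

Step 4
Reactants: 5 (2E,6E)-farnesyl bromide
Product: 6 (2E,6E)-farnesyl phenyl sulfone
Conditions: PhSO2Na, DMF, rt
Reagents that add atoms: sodium benzenesulfinate [Na+].[O-]S(=O)c1ccccc1
Why: SN2 S-alkylation of the sulfinate at the primary allylic carbon leaves both E alkenes untouched.

Step 5
Reactants: 6 (2E,6E)-farnesyl phenyl sulfone; 4 (2E,6E,10E)-12-bromo-3,7,11-trimethyldodeca-2,6,10-trienyl tert-butyldiphenylsilyl ether
Product: 8 racemic 13-(phenylsulfonyl)-all-E-hexaprenyl tert-butyldiphenylsilyl ether, via lithiated sulfone 7 (not isolated)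
Conditions: n-BuLi, THF, −78 °C; then 4, −78 → −20 °C
Reagents that add atoms: none
Why: In this alkylation of a sulfone-stabilised allylic carbanion (Biellmann-type head-to-tail coupling) the soft anion attacks the primary allylic bromide by SN2, and the new sulfonyl-bearing centre is racemic and is erased in step 6.

Step 6
Reactants: 8 racemic 13-(phenylsulfonyl)-all-E-hexaprenyl tert-butyldiphenylsilyl ether
Product: 9 all-E-hexaprenyl tert-butyldiphenylsilyl ether
Conditions: PdCl2(dppp) (5 mol %), LiEt3BH, THF, 0 °C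
Reagents that add atoms: none
Why: In this palladium-catalysed hydride desulfonylation zerovalent palladium ionises the allylic sulfone to a π-allyl complex and hydride goes to its less substituted end, so the trisubstituted alkene keeps its position and E geometry.

Step 7
Reactants: 9 all-E-hexaprenyl tert-butyldiphenylsilyl ether
Product: 10 all-E-hexaprenol, (2E,6E,10E,14E,18E)-3,7,11,15,19,23-hexamethyltetracosa-2,6,10,14,18,22-hexaen-1-ol
Conditions: Bu4NF, THF, rt
Reagents that add atoms: none
Why: Fluoride desilylation is driven by Si–F bond formation and nothing else in the polyene responds.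

Step 8
Reactants: 10 all-E-hexaprenol
Product: 11 all-E-hexaprenyl bromide
Conditions: PBr3 (0.4 equiv), Et2O, 0 °C, used crude
Reagents that add atoms: phosphorus tribromide BrP(Br)Br
Why: Classical PBr3 bromination of a polyprenol proceeds by SN2 on the phosphite ester and retains the 2E alkene.

Step 9
Reactants: 12 but-2-yn-1-ol
Product: 13 but-2-ynal
Conditions: MnO2, CH2Cl2, rt; filtered, dried, used as solution
Reagents that add atoms: none
Why: MnO2 oxidation of a propargylic alcohol stops at the aldehyde, and the volatile ynal is carried on in solution instead of being concentrated.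

Step 10
Reactants: 14 methyl propiolate; 13 but-2-ynal
Product: 16 racemic methyl 4-hydroxyhepta-2,5-diynoate, via lithium acetylide 15 (not isolated)
Conditions: LiN(SiMe3)2, THF, −78 °C; then 13; then AcOH, −78 °C
Reagents that add atoms: none
Why: This 1,2-addition of a lithium acetylide to an aldehyde is kept at −78 °C, where the ester-bearing acetylide does not self-condense, and the new C1 carbinol centre is racemic and is erased in step 19.

Step 11
Reactants: 16 racemic methyl 4-hydroxyhepta-2,5-diynoate
Product: 17 methyl 4-(tert-butyldimethylsilyloxy)hepta-2,5-diynoate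
Conditions: TBSOTf, 2,6-lutidine, CH2Cl2, −78 °C
Reagents that add atoms: tert-butyldimethylsilyl triflate CC(C)(C)[Si](C)(C)OS(=O)(=O)C(F)(F)F
Why: Silylation with a silyl triflate and a hindered non-nucleophilic base avoids the base-induced redox isomerisation and the aza-Michael addition to which γ-hydroxy ynoates are prone.

Step 12
Reactants: 17 methyl 4-(tert-butyldimethylsilyloxy)hepta-2,5-diynoate; 11 all-E-hexaprenyl bromide
Product: 19 methyl (2Z)-2-(all-E-hexaprenyl)-3-methyl-4-(tert-butyldimethylsilyloxy)hept-2-en-5-ynoate, via vinylcopper 18 (not isolated)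
Conditions: MeMgBr, CuBr·SMe2 (1:1), THF, −40 °C; 17 (slight excess over MeCu), −78 °C; then DMPU, 11 (limiting), −78 → −20 °C
Reagents that add atoms: methylmagnesium bromide C[Mg]Br
Why: In this tandem carbocupration–allylation of an ynoate, MeCu (which carries no second transferable methyl) adds syn across the ester-activated alkyne only and 18 is alkylated at the primary carbon of 11 with retention, so methyl and chain end up cis; if 18 relaxes to its allenolate, approach past the small methyl instead of the bulky silyloxypropargyl group gives the same 2Z isomer.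

Step 13
Reactants: 19 methyl (2Z)-2-(all-E-hexaprenyl)-3-methyl-4-(tert-butyldimethylsilyloxy)hept-2-en-5-ynoate
Product: 20 (2Z)-2-(all-E-hexaprenyl)-3-methyl-4-(tert-butyldimethylsilyloxy)hept-2-en-5-yn-1-ol
Conditions: i-Bu2AlH (2.5 equiv), CH2Cl2, −78 °C
Reagents that add atoms: none
Why: Hydride reduction of the enoate to the allylic alcohol is run at low temperature, where isolated alkynes, alkenes and the silyl ether are inert and silyl migration is suppressed.

Step 14
Reactants: 20 (2Z)-2-(all-E-hexaprenyl)-3-methyl-4-(tert-butyldimethylsilyloxy)hept-2-en-5-yn-1-ol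
Product: 21 (2Z)-2-(all-E-hexaprenyl)-3-methyl-4-(tert-butyldimethylsilyloxy)hept-2-en-5-ynal
Conditions: MnO2, CH2Cl2, rt
Reagents that add atoms: none
Why: Neutral heterogeneous MnO2 oxidation of an allylic alcohol gives the Z-enal without geometric isomerisation, and the silyl group on the C1 oxygen blocks lactol and furan formation.

Step 15
Reactants: 21 (2Z)-2-(all-E-hexaprenyl)-3-methyl-4-(tert-butyldimethylsilyloxy)hept-2-en-5-ynal; 22 ethynylmagnesium bromide
Product: 23 (4Z)-4-(all-E-hexaprenyl)-5-methyl-6-(tert-butyldimethylsilyloxy)non-4-ene-1,7-diyn-3-ol (epimer mixture)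
Conditions: THF, −78 → 0 °C
Reagents that add atoms: none
Why: In this Grignard 1,2-addition the fully substituted β carbon shuts off conjugate addition, the C4 carbinol forms without control as epimers that are erased in step 19, and any O-to-O silyl shift is levelled in step 16.

Step 16
Reactants: 23 (4Z)-4-(all-E-hexaprenyl)-5-methyl-6-(tert-butyldimethylsilyloxy)non-4-ene-1,7-diyn-3-ol
Product: 24 (4Z)-3,6-bis(tert-butyldimethylsilyloxy)-4-(all-E-hexaprenyl)-5-methylnon-4-ene-1,7-diyne (epimer mixture)
Conditions: TBSOTf, 2,6-lutidine, CH2Cl2, −78 → 0 °C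
Reagents that add atoms: tert-butyldimethylsilyl triflate CC(C)(C)[Si](C)(C)OS(=O)(=O)C(F)(F)F
Why: Silyl triflate silylation of the hindered alcohol masks the second doubly activated carbinol against ionisation, cyclodehydration and binding to rhodium.

Step 17
Reactants: 24 (4Z)-3,6-bis(tert-butyldimethylsilyloxy)-4-(all-E-hexaprenyl)-5-methylnon-4-ene-1,7-diyne; 25 acetylene
Product: 27 1,4-bis(tert-butyldimethylsilyloxy)-2,8-dimethyl-3-(all-E-hexaprenyl)-1,4-dihydronaphthalene (epimer mixture), via rhodacyclopentadiene 26 (not isolated)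
Conditions: RhCl(PPh3)3 (10 mol %), acetone-free HC≡CH (1 atm), toluene, 25 → 50 °C, 24 added by syringe pump
Reagents that add atoms: none
Why: After loss of PPh3, monovalent rhodium binds both alkynes of 24 and couples them oxidatively to the trivalent rhodacyclopentadiene 26, forming C4a–C8a; acetylene then inserts into a Rh–C bond and reductive elimination forms C5–C6 and C7–C8 and returns the catalyst. The closest known reaction type is the rhodium-catalysed [2+2+2] cycloaddition of tethered 1,6- and 1,7-diynes with gaseous acetylene, including diynes whose tether contains an arene C=C. Ring A (C1–C2–C3–C4–C4a–C8a, the future quinone ring) closes in the oxidative cyclisation as a six-membered carbocycle fused to the metallacycle, and ring B (C4a–C5–C6–C7–C8–C8a) closes in the insertion and reductive elimination as the new arene. No stereocentre is created and the C1/C4 epimers pass through unchanged. The step needs cross-cycloaddition instead of diyne self-reaction and alkyne instead of alkene participation: the tetrasubstituted Z-alkene holds the two arms cis so that intramolecular coupling is fast, slow addition into acetylene-saturated solution keeps free diyne scarce, and the seven tri- or tetrasubstituted alkenes bind rhodium too weakly to compete. Regiochemistry cannot go astray, because acetylene is symmetrical and the methyl-capped alkyne is already attached to C1.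

Step 18
Reactants: 27 1,4-bis(tert-butyldimethylsilyloxy)-2,8-dimethyl-3-(all-E-hexaprenyl)-1,4-dihydronaphthalene
Product: 28 2,8-dimethyl-3-(all-E-hexaprenyl)-1,4-dihydronaphthalene-1,4-diol (epimer mixture)
Conditions: Bu4NF, AcOH (1:1), THF, 0 °C → rt
Reagents that add atoms: none
Why: This fluoride desilylation is buffered so that the medium is neither acidic nor basic enough to trigger aromatising loss of water from the benzylic–allylic diol.

Step 19
Reactants: 28 2,8-dimethyl-3-(all-E-hexaprenyl)-1,4-dihydronaphthalene-1,4-diol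
Product: 31 2,8-dimethyl-3-(all-E-hexaprenyl)-1,4-naphthoquinone (8-methylmenaquinone-6), via hydroxy-enone 29 (not isolated), via naphthohydroquinone 30 (not isolated)
Conditions: MnO2 (excess), CH2Cl2, rt
Reagents that add atoms: none
Why: In this MnO2 oxidation of benzylic–allylic carbinols the first oxidation gives 29, the keto tautomer of 30, which aromatises by enolisation and is oxidised again to the quinone (direct oxidation of the second carbinol ends at the same compound), while the isolated trisubstituted alkenes are untouched and both carbinol centres vanish.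

**Compound list**

1 | (2E,6E)-farnesol | CC(C)=CCC/C(C)=C/CC/C(C)=C/CO | starting material
2 | (2E,6E)-farnesyl tert-butyldiphenylsilyl ether | CC(C)=CCC/C(C)=C/CC/C(C)=C/CO[Si](c1ccccc1)(c1ccccc1)C(C)(C)C | intermediate
3 | (2E,6E,10E)-12-(tert-butyldiphenylsilyloxy)-2,6,10-trimethyldodeca-2,6,10-trien-1-ol | OC/C(C)=C/CC/C(C)=C/CC/C(C)=C/CO[Si](c1ccccc1)(c1ccccc1)C(C)(C)C | intermediate
4 | (2E,6E,10E)-12-bromo-3,7,11-trimethyldodeca-2,6,10-trienyl tert-butyldiphenylsilyl ether | BrC/C(C)=C/CC/C(C)=C/CC/C(C)=C/CO[Si](c1ccccc1)(c1ccccc1)C(C)(C)C | intermediate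
5 | (2E,6E)-farnesyl bromide | CC(C)=CCC/C(C)=C/CC/C(C)=C/CBr | starting material
6 | (2E,6E)-farnesyl phenyl sulfone | CC(C)=CCC/C(C)=C/CC/C(C)=C/CS(=O)(=O)c1ccccc1 | intermediate
7 | α-lithiated farnesyl phenyl sulfone | CC(C)=CCC/C(C)=C/CC/C(C)=C/C([Li])S(=O)(=O)c1ccccc1 | intermediate
8 | racemic 13-(phenylsulfonyl)-all-E-hexaprenyl tert-butyldiphenylsilyl ether | CC(C)=CCC/C(C)=C/CC/C(C)=C/C(S(=O)(=O)c1ccccc1)C/C(C)=C/CC/C(C)=C/CC/C(C)=C/CO[Si](c1ccccc1)(c1ccccc1)C(C)(C)C | intermediate
9 | all-E-hexaprenyl tert-butyldiphenylsilyl ether | CC(C)=CCC/C(C)=C/CC/C(C)=C/CC/C(C)=C/CC/C(C)=C/CC/C(C)=C/CO[Si](c1ccccc1)(c1ccccc1)C(C)(C)C | intermediate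
10 | all-E-hexaprenol | CC(C)=CCC/C(C)=C/CC/C(C)=C/CC/C(C)=C/CC/C(C)=C/CC/C(C)=C/CO | intermediate
11 | all-E-hexaprenyl bromide | CC(C)=CCC/C(C)=C/CC/C(C)=C/CC/C(C)=C/CC/C(C)=C/CC/C(C)=C/CBr | intermediate
12 | but-2-yn-1-ol | CC#CCO | starting material
13 | but-2-ynal | CC#CC=O | intermediate
14 | methyl propiolate | C#CC(=O)OC | starting material
15 | methyl 3-lithiopropiolate | [Li]C#CC(=O)OC | intermediate
16 | racemic methyl 4-hydroxyhepta-2,5-diynoate | CC#CC(O)C#CC(=O)OC | intermediate
17 | methyl 4-(tert-butyldimethylsilyloxy)hepta-2,5-diynoate | CC#CC(O[Si](C)(C)C(C)(C)C)C#CC(=O)OC | intermediate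
18 | α-cuprio enoate, copper cis to the new methyl | COC(=O)/C([Cu])=C(/C)C(O[Si](C)(C)C(C)(C)C)C#CC | intermediate
19 | methyl (2Z)-2-(all-E-hexaprenyl)-3-methyl-4-(tert-butyldimethylsilyloxy)hept-2-en-5-ynoate | CC(C)=CCC/C(C)=C/CC/C(C)=C/CC/C(C)=C/CC/C(C)=C/CC/C(C)=C/C/C(C(=O)OC)=C(\C)C(O[Si](C)(C)C(C)(C)C)C#CC | intermediate
20 | (2Z)-2-(all-E-hexaprenyl)-3-methyl-4-(tert-butyldimethylsilyloxy)hept-2-en-5-yn-1-ol | CC(C)=CCC/C(C)=C/CC/C(C)=C/CC/C(C)=C/CC/C(C)=C/CC/C(C)=C/C/C(CO)=C(\C)C(O[Si](C)(C)C(C)(C)C)C#CC | intermediate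
21 | (2Z)-2-(all-E-hexaprenyl)-3-methyl-4-(tert-butyldimethylsilyloxy)hept-2-en-5-ynal | CC(C)=CCC/C(C)=C/CC/C(C)=C/CC/C(C)=C/CC/C(C)=C/CC/C(C)=C/C/C(C=O)=C(\C)C(O[Si](C)(C)C(C)(C)C)C#CC | intermediate
22 | ethynylmagnesium bromide | C#C[Mg]Br | starting material
23 | (4Z)-4-(all-E-hexaprenyl)-5-methyl-6-(tert-butyldimethylsilyloxy)non-4-ene-1,7-diyn-3-ol, epimer mixture | CC(C)=CCC/C(C)=C/CC/C(C)=C/CC/C(C)=C/CC/C(C)=C/CC/C(C)=C/C/C(C(O)C#C)=C(\C)C(O[Si](C)(C)C(C)(C)C)C#CC | intermediate
24 | (4Z)-3,6-bis(tert-butyldimethylsilyloxy)-4-(all-E-hexaprenyl)-5-methylnon-4-ene-1,7-diyne, epimer mixture | CC(C)=CCC/C(C)=C/CC/C(C)=C/CC/C(C)=C/CC/C(C)=C/CC/C(C)=C/C/C(C(O[Si](C)(C)C(C)(C)C)C#C)=C(\C)C(O[Si](C)(C)C(C)(C)C)C#CC | intermediate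
25 | acetylene | C#C | starting material
26 | chlororhodacyclopentadiene fused to ring A (PPh3 ligands omitted) | CC(C)=CCC/C(C)=C/CC/C(C)=C/CC/C(C)=C/CC/C(C)=C/CC/C(C)=C/CC1=C(C)C(O[Si](C)(C)C(C)(C)C)C2=C(C)[Rh](Cl)C=C2C1O[Si](C)(C)C(C)(C)C | intermediate
27 | 1,4-bis(tert-butyldimethylsilyloxy)-2,8-dimethyl-3-(all-E-hexaprenyl)-1,4-dihydronaphthalene, epimer mixture | CC(C)=CCC/C(C)=C/CC/C(C)=C/CC/C(C)=C/CC/C(C)=C/CC/C(C)=C/CC1=C(C)C(O[Si](C)(C)C(C)(C)C)c2c(C)cccc2C1O[Si](C)(C)C(C)(C)C | intermediate
28 | 2,8-dimethyl-3-(all-E-hexaprenyl)-1,4-dihydronaphthalene-1,4-diol, epimer mixture | CC(C)=CCC/C(C)=C/CC/C(C)=C/CC/C(C)=C/CC/C(C)=C/CC/C(C)=C/CC1=C(C)C(O)c2c(C)cccc2C1O | intermediate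
29 | 4-hydroxy-3,5-dimethyl-2-(all-E-hexaprenyl)naphthalen-1(4H)-one (ketone at C4, carbinol at C1 of the target numbering) | CC(C)=CCC/C(C)=C/CC/C(C)=C/CC/C(C)=C/CC/C(C)=C/CC/C(C)=C/CC1=C(C)C(O)c2c(C)cccc2C1=O | intermediate
30 | 2,8-dimethyl-3-(all-E-hexaprenyl)naphthalene-1,4-diol | CC(C)=CCC/C(C)=C/CC/C(C)=C/CC/C(C)=C/CC/C(C)=C/CC/C(C)=C/Cc1c(C)c(O)c2c(C)cccc2c1O | intermediate
31 | 2,8-dimethyl-3-(all-E-hexaprenyl)-1,4-naphthoquinone (CID101244058) | CC(C)=CCC/C(C)=C/CC/C(C)=C/CC/C(C)=C/CC/C(C)=C/CC/C(C)=C/CC1=C(C)C(=O)c2c(C)cccc2C1=O | target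

**Total step count:** 19. **Longest linear sequence:** 15 (steps 1, 2, 3, 5, 6, 7, 8, 12, 13, 14, 15, 16, 17, 18, 19).

**Steps most likely to fail**

First, step 17. Oxidative cyclisation of the crowded 1,7-diyne may be slow. That would leave room for self-oligomerisation of the diyne, polymerisation of acetylene on rhodium, or thermal loss of silanol. The fallback gives up the cycloaddition, sets out from hexaprenol 10 and comes back at hydroquinone 30.
- Commercial 2-bromo-6-methylphenol is oxidised with (KSO3)2NO (Teuber oxidation) to 2-bromo-6-methyl-1,4-benzoquinone F1.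
- Diels–Alder reaction with (E)-penta-1,3-diene takes place at the brominated alkene. The methyl-bearing diene terminus bonds to the C–Br carbon, and this gives the bromo adduct F2.
- Et3N removes HBr to give 2,8-dimethyl-5,8-dihydronaphthalene-1,4-dione F3.
- MnO2 aromatises F3 to 2,8-dimethyl-1,4-naphthoquinone F4.
- Na2S2O4 reduces F4 to 2,8-dimethylnaphthalene-1,4-diol F5.
- Friedel–Crafts allylation of F5 with 10, promoted by BF3·OEt2, occurs at C3, the only free position of that ring. It gives 30, which is oxidised as in step 19.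

Second, step 12. Alkylation of the ester-stabilised vinylcopper may be sluggish. Warming would then erode the alkene geometry through the allenolate, allow SN2' attack on the allylic bromide, or end in simple protonation. The fallback separates the two bond formations, sets out from 17 and 11 and comes back at 19.
- Adduct 18 is quenched with I2 to give methyl (E)-2-iodo-3-methyl-4-(tert-butyldimethylsilyloxy)hept-2-en-5-ynoate F6, which can be purified to a single geometry.
- Bromide 11 is converted with Bu3SnLi into all-E-hexaprenyltributylstannane F7.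
- A Stille coupling (Pd2(dba)3, AsPh3, CuI, DMF) joins F6 and F7 at the primary allyl carbon.

Third, step 18. Ionisation at the benzylic–allylic carbinol carbons may cause aromatising loss of water during or after desilylation. The fallback makes this the intended path, sets out from 27 and comes back at 31.
- After fluoride treatment, crude 28 is exposed to pyridinium p-toluenesulfonate so that dehydration goes to completion.
- This gives 3,5-dimethyl-2-(all-E-hexaprenyl)naphthalen-1-ol F8 and 2,8-dimethyl-3-(all-E-hexaprenyl)naphthalen-1-ol F9, each with a free para position.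
- Teuber oxidation with (KSO3)2NO converts both naphthols into the same quinone.

**Further compounds**

F1 | step 17 | 2-bromo-6-methyl-1,4-benzoquinone | CC1=CC(=O)C=C(Br)C1=O
F2 | step 17 | 8a-bromo-2,8-dimethyl-4a,5,8,8a-tetrahydronaphthalene-1,4-dione (racemic endo adduct, stereocentres erased) | CC1=CC(=O)C2CC=CC(C)C2(Br)C1=O
F3 | step 17 | 2,8-dimethyl-5,8-dihydronaphthalene-1,4-dione (racemic) | CC1=CC(=O)C2=C(C1=O)C(C)C=CC2
F4 | step 17 | 2,8-dimethyl-1,4-naphthoquinone | CC1=CC(=O)c2cccc(C)c2C1=O
F5 | step 17 | 2,8-dimethylnaphthalene-1,4-diol | Cc1cc(O)c2cccc(C)c2c1O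
F6 | step 12 | methyl (E)-2-iodo-3-methyl-4-(tert-butyldimethylsilyloxy)hept-2-en-5-ynoate | COC(=O)/C(I)=C(/C)C(O[Si](C)(C)C(C)(C)C)C#CC
F7 | step 12 | all-E-hexaprenyltributylstannane | CC(C)=CCC/C(C)=C/CC/C(C)=C/CC/C(C)=C/CC/C(C)=C/CC/C(C)=C/C[Sn](CCCC)(CCCC)CCCC
F8 | step 18 | 3,5-dimethyl-2-(all-E-hexaprenyl)naphthalen-1-ol | CC(C)=CCC/C(C)=C/CC/C(C)=C/CC/C(C)=C/CC/C(C)=C/CC/C(C)=C/Cc1c(C)cc2c(C)cccc2c1O
F9 | step 18 | 2,8-dimethyl-3-(all-E-hexaprenyl)naphthalen-1-ol | CC(C)=CCC/C(C)=C/CC/C(C)=C/CC/C(C)=C/CC/C(C)=C/CC/C(C)=C/Cc1cc2cccc(C)c2c(O)c1C
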